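Assumption: elemicin (5-allyl-1,2,3-trimethoxybenzene) is bought as such; it is otherwise one O-methylation away from the flavour chemical 4-allyl-2,6-dimethoxyphenol.

**Retrosynthetic overview**
- Target ⇒ its O-benzyl ether (hydrogenolysis) ⇒ (R)-4-(3,4,5-trimethoxybenzyl)butyrolactone plus 4-benzyloxy-3-methoxybenzyl bromide (trans-selective enolate alkylation sets C3).
- Key disconnection: the ring C5–O1 bond of that lactone, formed together with the C4 stereocentre by a catalytic desymmetrising Baeyer–Villiger oxidation of prochiral 3-(3,4,5-trimethoxybenzyl)cyclobutanone.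
- Cyclobutanone ⇒ elemicin plus dichloroketene ([2+2], then dechlorination in the same flask).
- Ring order: the cyclobutanone first, then its oxidative expansion to the five-membered lactone, the only ring of the target.

**Route**

Step 1
Reactants: 1 elemicin (5-allyl-1,2,3-trimethoxybenzene); 2 trichloroacetyl chloride
Product: 5 3-(3,4,5-trimethoxybenzyl)cyclobutan-1-one, via dichloroketene 3 (not isolated), via dichlorocyclobutanone 4 (not isolated)
Conditions: Zn–Cu couple, Et2O/DME, 0 °C to rt, ultrasound; then Zn dust, AcOH, same flask, 50 °C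
Reagents that add atoms: none
Why: Dichloroketene 3, made in the flask by zinc dechlorination of 2, adds to the terminal alkene of 1 in a regioselective ketene [2+2] cycloaddition (carbonyl carbon to the CH2 terminus) to give 4, whose two C–Cl bonds are then removed by Zn/AcOH reductive dehalogenation, leaving the achiral, prochiral ketone 5.

Step 2
Reactants: 5 3-(3,4,5-trimethoxybenzyl)cyclobutan-1-one
Product: 7 (4R)-4-(3,4,5-trimethoxybenzyl)dihydrofuran-2(3H)-one, via Criegee adduct 6 (not isolated)
Conditions: confined chiral imidodiphosphorimidate (IDPi) Brønsted acid (N-triflyl core, 3,3'-diaryl-BINOL arms; 3 mol%; the antipode that gives R, fixed by one test run), 30% aq. H2O2 (1.5 equiv), CHCl3, −40 °C; Na2SO3 quench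
Reagents that add atoms: hydrogen peroxide, OO
Why: Proposed new method: a confined IDPi acid as catalyst for the desymmetrising Baeyer–Villiger oxidation of a 3-(arylmethyl)cyclobutanone. The acid promotes addition of H2O2 to the carbonyl of 5 to give the achiral Criegee adduct 6, which stays hydrogen-bonded and ion-paired inside the chiral pocket. Only one of the two enantiotopic ring CH2 groups can then lie antiperiplanar to the O–O bond and migrate, which forms the ring C–O bond and fixes C4 as R in the same event. The narrow pocket is meant to read the flexible, remote arylmethyl group, which open BINOL-phosphoric acids are expected to discriminate less well, and the low temperature with a non-peracid oxidant spares the electron-rich arene. The closest known reaction type is the chiral-phosphoric-acid-catalysed Baeyer–Villiger desymmetrisation of 3-substituted cyclobutanones with H2O2.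

Step 3
Reactants: 8 (4-benzyloxy-3-methoxyphenyl)methanol
Product: 9 1-(benzyloxy)-4-(bromomethyl)-2-methoxybenzene (4-benzyloxy-3-methoxybenzyl bromide)
Conditions: PBr3 (0.4 equiv), Et2O, 0 °C, 1 h; used fresh
Reagents that add atoms: phosphorus tribromide, BrP(Br)Br
Why: Conversion of a benzylic alcohol to the bromide with PBr3 (bromide displacement on the phosphite ester), under which the aryl benzyl ether and the methoxy group are inert; no stereocentre is involved.

Step 4
Reactants: 7 (4R)-4-(3,4,5-trimethoxybenzyl)dihydrofuran-2(3H)-one; 9 4-benzyloxy-3-methoxybenzyl bromide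
Product: 11 (3R,4R)-3-(4-benzyloxy-3-methoxybenzyl)-4-(3,4,5-trimethoxybenzyl)dihydrofuran-2(3H)-one, via lithium enolate 10 (not isolated)
Conditions: LiN(SiMe3)2 (1.1 equiv), THF, −78 °C; then 9, DMPU, −78 to −40 °C; aq. NH4Cl
Reagents that add atoms: none
Why: Lithium enolate alkylation (SN2) of a 4-substituted butyrolactone, in which the bromide approaches the planar enolate 10 on the face opposite the C4 arylmethyl group, so C3 is set as R, trans to C4.

Step 5
Reactants: 11 (3R,4R)-3-(4-benzyloxy-3-methoxybenzyl)-4-(3,4,5-trimethoxybenzyl)dihydrofuran-2(3H)-one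
Product: 12 (3R,4R)-3-(4-hydroxy-3-methoxybenzyl)-4-(3,4,5-trimethoxybenzyl)dihydrofuran-2(3H)-one (target)
Conditions: H2 (1 atm), 10% Pd/C, EtOAc/EtOH, rt
Reagents that add atoms: none
Why: Catalytic hydrogenolysis of the aryl benzyl ether frees the phenol under neutral conditions that leave the lactone, the methyl ethers and both stereocentres untouched.

**Compound list**

1 | elemicin (5-allyl-1,2,3-trimethoxybenzene) | C=CCc1cc(OC)c(OC)c(OC)c1 | starting material
2 | trichloroacetyl chloride | ClC(Cl)(Cl)C(Cl)=O | starting material
3 | dichloroketene | ClC(Cl)=C=O | intermediate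
4 | 2,2-dichloro-3-(3,4,5-trimethoxybenzyl)cyclobutan-1-one (racemic) | O=C1CC(Cc2cc(OC)c(OC)c(OC)c2)C1(Cl)Cl | intermediate
5 | 3-(3,4,5-trimethoxybenzyl)cyclobutan-1-one | O=C1CC(Cc2cc(OC)c(OC)c(OC)c2)C1 | intermediate
6 | 1-hydroperoxy-3-(3,4,5-trimethoxybenzyl)cyclobutan-1-ol (Criegee adduct, cis/trans, achiral) | OOC1(O)CC(Cc2cc(OC)c(OC)c(OC)c2)C1 | intermediate
7 | (4R)-4-(3,4,5-trimethoxybenzyl)dihydrofuran-2(3H)-one | O=C1OC[C@@H](C1)Cc1cc(OC)c(OC)c(OC)c1 | intermediate
8 | (4-benzyloxy-3-methoxyphenyl)methanol | COc1cc(CO)ccc1OCc1ccccc1 | starting material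
9 | 1-(benzyloxy)-4-(bromomethyl)-2-methoxybenzene | COc1cc(CBr)ccc1OCc1ccccc1 | intermediate
10 | lithium (4R)-4-(3,4,5-trimethoxybenzyl)-4,5-dihydrofuran-2-olate | [Li+].[O-]C1=C[C@H](CO1)Cc1cc(OC)c(OC)c(OC)c1 | intermediate
11 | (3R,4R)-3-(4-benzyloxy-3-methoxybenzyl)-4-(3,4,5-trimethoxybenzyl)dihydrofuran-2(3H)-one | COc1cc(C[C@H]2C(=O)OC[C@@H]2Cc2cc(OC)c(OC)c(OC)c2)ccc1OCc1ccccc1 | intermediate
12 | (3R,4R)-3-(4-hydroxy-3-methoxybenzyl)-4-(3,4,5-trimethoxybenzyl)dihydrofuran-2(3H)-one | COc1cc(C[C@H]2C(=O)OC[C@@H]2Cc2cc(OC)c(OC)c(OC)c2)ccc1O | target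

**Step count**

Total steps: 5. Longest linear sequence: 4 (1 → 5 → 7 → 11 → 12); step 3 is a one-step side branch.

**Three steps most likely to fail**

Step 2 (the proposed new oxidation). The risk is insufficient enantioselectivity, or a catalyst slowed by water. The fallback sets out from 5 and comes back at 7, and uses known chemistry: the desymmetrisation is handed to a flavin-dependent Baeyer–Villiger monooxygenase. Growing cells of Cunninghamella echinulata, or E. coli expressing a cyclohexanone-monooxygenase-type enzyme of R preference, are used with air as oxidant and glucose for cofactor recycling in aqueous buffer at 24–30 °C. This biocatalytic oxidation is established for 3-(arylmethyl)cyclobutanones and gives the (R)-lactones in high ee. It replaces acid/peroxide chemocatalysis by an enzyme with O2 and makes no compound beyond those already listed.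

Step 1 (one-flask cycloaddition and dechlorination). The risks are zinc-chloride-promoted side reactions of the electron-rich arene and incomplete dechlorination. The fallback sets out from 1 and comes back at 5 by a keteniminium [2+2] route. N,N-Dimethylacetamide, Tf2O and 2,4,6-collidine in refluxing 1,2-dichloroethane generate N,N-dimethylketeniminium triflate F1. This adds to the allyl group of 1 to give N,N-dimethyl-3-(3,4,5-trimethoxybenzyl)cyclobutan-1-iminium triflate F2, and aqueous NaHCO3 hydrolysis then releases 5. No chlorine and no zinc reduction are involved.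

Step 4 (enolate alkylation). The risks are a labile bromide, double alkylation and incomplete conversion. The fallback sets out from 7 and comes back at 12 by an aldol and hydrogenolysis sequence. Lithium enolate 10 is added to bought 4-benzyloxy-3-methoxybenzaldehyde (THF, −78 °C). This gives (3S,4R)-3-[(4-benzyloxy-3-methoxyphenyl)(hydroxy)methyl]-4-(3,4,5-trimethoxybenzyl)dihydrofuran-2(3H)-one F3 as a mixture of carbinol epimers, trans across the ring. Hydrogenolysis (H2, 10% Pd/C, AcOH, trace HClO4, rt) then removes the benzylic hydroxyl and the O-benzyl group together and gives 12 directly, so neither 9 nor 11 is needed.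

**Further compounds**

F1 | step 1 | N,N-dimethylketeniminium triflate | C=C=[N+](C)C.[O-]S(=O)(=O)C(F)(F)F
F2 | step 1 | N,N-dimethyl-3-(3,4,5-trimethoxybenzyl)cyclobutan-1-iminium triflate | C[N+](C)=C1CC(Cc2cc(OC)c(OC)c(OC)c2)C1.[O-]S(=O)(=O)C(F)(F)F
F0 | step 2 | none | none
F3 | step 4 | (3S,4R)-3-[(4-benzyloxy-3-methoxyphenyl)(hydroxy)methyl]-4-(3,4,5-trimethoxybenzyl)dihydrofuran-2(3H)-one (carbinol epimers) | COc1cc(C(O)[C@H]2C(=O)OC[C@@H]2Cc2cc(OC)c(OC)c(OC)c2)ccc1OCc1ccccc1
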